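Ring atoms: C1 bears NH2 and CO2H, C2 the octanoate, C3 OH and phenyl, then C4, C5. Everything rests on cutting the C2–C3 bond of the cyclopentane. Both carbons carry oxygen, so C2 can be read as a formyl carbon on the fully substituted C1 and C3 as a benzoyl carbon. A triazolylidene carbene inverts the polarity of that formyl group. In one operation it closes the five-membered ring, sets the C3 carbinol centre and leaves a C2 ketone for a later directed reduction. The precursor is an open-chain keto aldehyde, an α-formyl-α-(3-oxo-3-phenylpropyl)glycine carrying NHCbz and a benzyl ester. Its quaternary C1 stems from L-serine by alkylation with retention.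

Key step: step 7

**Remarks on the chemistry**
- **Configuration:** the target is (1S,2R,3S). N and C3–OH lie on one face of the ring; CO2H, C2–O and phenyl lie on the other. C1 is L-serine with its α-hydrogen replaced by C5 with retention, and the serine CH2OH is C2.
- **Order of events:** nitrogen and C3 stand in a γ-amino ketone relation (N–C1–C5–C4–C3). A free amine would condense with the phenyl ketone to a 2-phenyl-1-pyrroline. C3 is therefore carried as the styrene carbon of a cinnamyl group and is oxidised only after nitrogen bears Cbz.
- **Protecting groups:** the benzyl ester is present from the first compound. Boc on the acetal nitrogen allows mild release of the amino alcohol. Cbz and benzyl leave together by neutral hydrogenolysis, because acid would ionise the tertiary benzylic C3–OH. The carbamate N–H is kept as a hydrogen-bond donor for the key step.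
- **Assumption:** the (5aR,10bS) antipode of the aminoindanol-derived triazolium salt is taken as the matched one; both antipodes are commercial and the choice changes no structure of the route.

**Step 1**
Reactants: 1 L-serine benzyl ester hydrochloride; 2 pivalaldehyde
Product: 3 benzyl (4S)-2-tert-butyl-1,3-oxazolidine-4-carboxylate (both C2 epimers)
Conditions: Et3N (1.05 equiv), pentane, reflux, Dean–Stark trap
Reagents that add atoms: pivalaldehyde 2, CC(C)(C)C=O
Why: Condensation of a 1,2-amino alcohol with an aldehyde (N,O-acetal formation) is driven by azeotropic removal of water, leaves the serine centre untouched, and gives C2 epimers whose proportion is irrelevant because they interconvert through the open imine.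

**Step 2**
Reactants: 3 benzyl (4S)-2-tert-butyl-1,3-oxazolidine-4-carboxylate
Product: 4 4-benzyl 3-tert-butyl (2R,4S)-2-tert-butyl-1,3-oxazolidine-3,4-dicarboxylate (tert-butyl cis to the ester)
Conditions: Boc2O (1.2 equiv), THF, rt → 45 °C; chromatography to remove any trans isomer
Reagents that add atoms: di-tert-butyl dicarbonate, CC(C)(C)OC(=O)OC(=O)OC(C)(C)C
Why: N-Acylation with Boc2O (carbamate formation) runs as a dynamic kinetic resolution, since the C2 epimers of 3 equilibrate through the imine and the cis isomer, whose nitrogen is open on the face away from both substituents, is captured faster, which sets the acetal centre as (2R).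

**Step 3**
Reactants: 4 4-benzyl 3-tert-butyl (2R,4S)-2-tert-butyl-1,3-oxazolidine-3,4-dicarboxylate; 5 (E)-cinnamyl bromide
Product: 7 4-benzyl 3-tert-butyl (2R,4S)-2-tert-butyl-4-[(2E)-3-phenylprop-2-en-1-yl]-1,3-oxazolidine-3,4-dicarboxylate (cinnamyl trans to tert-butyl), via lithium enolate 6 (not isolated)
Conditions: LDA (1.1 equiv), THF–DMPU 9:1, −78 °C, 30 min; then 5 (1.5 equiv), −78 °C
Reagents that add atoms: (E)-cinnamyl bromide 5, BrC/C=C/c1ccccc1
Why: Ester enolate alkylation with self-regeneration of the stereocentre: in planar enolate 6 only the acetal centre is left, its tert-butyl group covers one face, and the reactive allylic bromide enters by SN2 at its primary carbon from the other face, the one the α-hydrogen occupied, so the future C1 forms with retention at a temperature at which the enolate does not yet open by β-elimination.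

**Step 4**
Reactants: 7 4-benzyl 3-tert-butyl (2R,4S)-2-tert-butyl-4-cinnamyl-1,3-oxazolidine-3,4-dicarboxylate
Product: 9 benzyl (2S,4E)-2-{[(benzyloxy)carbonyl]amino}-2-(hydroxymethyl)-5-phenylpent-4-enoate, via amino alcohol hydrochloride 8 (not isolated)
Conditions: HCl (4 M in dioxane)–H2O 10:1, 0 °C → rt; evaporation to dryness (pivalaldehyde leaves); then CbzCl (1.1 equiv), NaHCO3, THF–H2O, 0 °C → rt
Reagents that add atoms: benzyl chloroformate, O=C(Cl)OCc1ccccc1
Why: Acidolysis of the Boc group turns the robust N-acyl acetal into a basic N–H oxazolidine that hydrolyses under the same mild conditions without harm to the hindered benzyl ester or the styrene, and Schotten–Baumann acylation then caps the amine in preference to the neopentyl-type alcohol, while the quaternary centre cannot racemise and no ketone is present to trap the free amine.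

**Step 5**
Reactants: 9 benzyl (2S,4E)-2-{[(benzyloxy)carbonyl]amino}-2-(hydroxymethyl)-5-phenylpent-4-enoate
Product: 10 benzyl (2S)-2-{[(benzyloxy)carbonyl]amino}-2-(hydroxymethyl)-5-oxo-5-phenylpentanoate
Conditions: FePcF16 (iron hexadecafluorophthalocyanine, 5 mol %), Et3SiH (2.5 equiv), O2 (1 atm), EtOH, rt
Reagents that add atoms: dioxygen, O=O
Why: Iron-hydride hydrogen atom transfer (the Wacker-type variant of the Mukaiyama hydration, known for β-alkylstyrenes) puts hydrogen on C4 because only this gives the benzylic radical at C3, which takes up O2 and collapses from the peroxide to the aryl ketone, while carbamate, ester and alcohol are inert under these neutral conditions.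

**Step 6**
Reactants: 10 benzyl (2S)-2-{[(benzyloxy)carbonyl]amino}-2-(hydroxymethyl)-5-oxo-5-phenylpentanoate
Product: 11 benzyl (2S)-2-{[(benzyloxy)carbonyl]amino}-2-formyl-5-oxo-5-phenylpentanoate
Conditions: DMP (1.3 equiv), CH2Cl2, 0 °C → rt; short silica pad, used at once
Reagents that add atoms: none
Why: The Dess–Martin oxidation stops at the aldehyde under almost neutral, non-nucleophilic conditions, ketone and carbamate are spectators, and the formyl group sits on a carbon without hydrogen so that neither enolisation nor epimerisation can follow.

**Step 7**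
Reactants: 11 benzyl (2S)-2-{[(benzyloxy)carbonyl]amino}-2-formyl-5-oxo-5-phenylpentanoate
Product: 12 benzyl (1S,3S)-1-{[(benzyloxy)carbonyl]amino}-3-hydroxy-2-oxo-3-phenylcyclopentane-1-carboxylate (C3–OH cis to N)
Conditions: (5aR,10bS)-2-(pentafluorophenyl)-5a,10b-dihydro-4H,6H-indeno[2,1-b][1,2,4]triazolo[4,3-d][1,4]oxazinium tetrafluoroborate (20 mol %), iPr2NEt (20 mol %), toluene (0.05 M), 4 Å MS, Ar, rt → 40 °C
Reagents that add atoms: none
Why: Deprotonation of the triazolium salt gives the carbene, which adds to the C2 formyl group; proton transfer produces the enaminol (Breslow intermediate), an acyl anion equivalent that attacks the C3 benzoyl carbon, and collapse of the adduct expels the carbene and leaves a C2 ketone beside the new C3 carbinol. The closest known reaction type is the carbene-catalysed intramolecular crossed aldehyde–ketone benzoin reaction, established for five- and six-membered tertiary ketols from aliphatic aldehydes and ketones. The cyclopentane closes in a 5-exo-trig mode at the ketone C=O, with the enaminol double bond exocyclic to the forming ring. C3 is the only new stereocentre: hydrogen bonds from the enaminol O–H and the carbamate N–H to the ketone oxygen hold that oxygen on the nitrogen face and push phenyl to the ester face, which gives (3S), and the indane wall of the matched catalyst screens the competing ketone face. The step needs donor/acceptor chemoselectivity and integrity of C1: only the aldehyde can bind the carbene productively, an aldol between C4 and C2 would need a four-membered ring, and C1 carries no hydrogen. A weak amine base in dry, alcohol-free toluene keeps the formyl group of 11 and the β-keto ester of 12 from retro-Claisen cleavage.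

**Step 8**
Reactants: 12 benzyl (1S,3S)-1-{[(benzyloxy)carbonyl]amino}-3-hydroxy-2-oxo-3-phenylcyclopentane-1-carboxylate
Product: 13 benzyl (1S,2R,3S)-1-{[(benzyloxy)carbonyl]amino}-2,3-dihydroxy-3-phenylcyclopentane-1-carboxylate (trans-diol)
Conditions: Me4NBH(OAc)3 (5 equiv), MeCN–AcOH 1:1, −20 °C → rt
Reagents that add atoms: none
Why: In this Saksena–Evans directed reduction the C3 hydroxyl replaces an acetate on boron and the bound hydride passes to C2 on the face that carries C3–OH and N, which is also the open face because phenyl and CO2Bn screen the other, so the new C2–OH ends trans to C3–OH, (2R), while ester and carbamate are not reduced.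

**Step 9**
Reactants: 13 benzyl (1S,2R,3S)-1-{[(benzyloxy)carbonyl]amino}-2,3-dihydroxy-3-phenylcyclopentane-1-carboxylate; 14 octanoyl chloride
Product: 15 benzyl (1S,2R,3S)-1-{[(benzyloxy)carbonyl]amino}-3-hydroxy-2-(octanoyloxy)-3-phenylcyclopentane-1-carboxylate
Conditions: 14 (1.5 equiv), pyridine (3 equiv), DMAP (0.2 equiv), CH2Cl2, 0 °C → rt
Reagents that add atoms: octanoyl chloride 14, CCCCCCCC(=O)Cl
Why: DMAP-catalysed esterification through the acylpyridinium ion distinguishes the secondary C2 hydroxyl from the tertiary benzylic C3 hydroxyl and from the carbamate N–H, neither of which is acylated under these mild conditions, and no stereocentre is touched.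

**Step 10**
Reactants: 15 benzyl (1S,2R,3S)-1-{[(benzyloxy)carbonyl]amino}-3-hydroxy-2-(octanoyloxy)-3-phenylcyclopentane-1-carboxylate
Product: 16 fusarilin A, (1S,2R,3S)-1-amino-3-hydroxy-2-(octanoyloxy)-3-phenylcyclopentane-1-carboxylic acid
Conditions: H2 (1 atm), 10% Pd/C, MeOH, rt
Reagents that add atoms: none
Why: Catalytic hydrogenolysis cleaves both O-benzyl bonds (the carbamic acid then loses CO2) in neutral medium, in which a tertiary benzylic alcohol and the octanoate persist, and the trans relation of C1–N and C2–O blocks an O-to-N acyl shift, which would need a trans-fused bicyclic intermediate.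

**Compound list**
1 | L-serine benzyl ester hydrochloride | Cl.N[C@@H](CO)C(=O)OCc1ccccc1 | starting material
2 | pivalaldehyde | CC(C)(C)C=O | starting material
3 | benzyl (4S)-2-tert-butyl-1,3-oxazolidine-4-carboxylate (both C2 epimers) | CC(C)(C)C1OC[C@@H](C(=O)OCc2ccccc2)N1 | intermediate
4 | 4-benzyl 3-tert-butyl (2R,4S)-2-tert-butyl-1,3-oxazolidine-3,4-dicarboxylate | CC(C)(C)[C@H]1OC[C@@H](C(=O)OCc2ccccc2)N1C(=O)OC(C)(C)C | intermediate
5 | (E)-cinnamyl bromide | BrC/C=C/c1ccccc1 | starting material
6 | lithium enolate of 4 | CC(C)(C)[C@H]1OCC(=C([O-])OCc2ccccc2)N1C(=O)OC(C)(C)C.[Li+] | intermediate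
7 | 4-benzyl 3-tert-butyl (2R,4S)-2-tert-butyl-4-[(2E)-3-phenylprop-2-en-1-yl]-1,3-oxazolidine-3,4-dicarboxylate | CC(C)(C)[C@H]1OC[C@@](C/C=C/c2ccccc2)(C(=O)OCc2ccccc2)N1C(=O)OC(C)(C)C | intermediate
8 | benzyl (2S,4E)-2-amino-2-(hydroxymethyl)-5-phenylpent-4-enoate hydrochloride | Cl.OC[C@](N)(C(=O)OCc1ccccc1)C/C=C/c1ccccc1 | intermediate
9 | benzyl (2S,4E)-2-{[(benzyloxy)carbonyl]amino}-2-(hydroxymethyl)-5-phenylpent-4-enoate | OC[C@](NC(=O)OCc1ccccc1)(C(=O)OCc1ccccc1)C/C=C/c1ccccc1 | intermediate
10 | benzyl (2S)-2-{[(benzyloxy)carbonyl]amino}-2-(hydroxymethyl)-5-oxo-5-phenylpentanoate | OC[C@](NC(=O)OCc1ccccc1)(C(=O)OCc1ccccc1)CCC(=O)c1ccccc1 | intermediate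
11 | benzyl (2S)-2-{[(benzyloxy)carbonyl]amino}-2-formyl-5-oxo-5-phenylpentanoate | O=C[C@](NC(=O)OCc1ccccc1)(C(=O)OCc1ccccc1)CCC(=O)c1ccccc1 | intermediate
12 | benzyl (1S,3S)-1-{[(benzyloxy)carbonyl]amino}-3-hydroxy-2-oxo-3-phenylcyclopentane-1-carboxylate | O=C1[C@](NC(=O)OCc2ccccc2)(C(=O)OCc2ccccc2)CC[C@]1(O)c1ccccc1 | intermediate
13 | benzyl (1S,2R,3S)-1-{[(benzyloxy)carbonyl]amino}-2,3-dihydroxy-3-phenylcyclopentane-1-carboxylate | O[C@@H]1[C@](NC(=O)OCc2ccccc2)(C(=O)OCc2ccccc2)CC[C@]1(O)c1ccccc1 | intermediate
14 | octanoyl chloride | CCCCCCCC(=O)Cl | starting material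
15 | benzyl (1S,2R,3S)-1-{[(benzyloxy)carbonyl]amino}-3-hydroxy-2-(octanoyloxy)-3-phenylcyclopentane-1-carboxylate | CCCCCCCC(=O)O[C@@H]1[C@](NC(=O)OCc2ccccc2)(C(=O)OCc2ccccc2)CC[C@]1(O)c1ccccc1 | intermediate
16 | fusarilin A | CCCCCCCC(=O)O[C@@H]1[C@](N)(C(=O)O)CC[C@]1(O)c1ccccc1 | target

Total step count: 10. Longest linear sequence: 10 steps (from 1 to 16).

**Steps most likely to fail**

**Step 7.** Four processes threaten this step:
- slow addition of the carbene to a formyl group on a fully substituted carbon;
- cleavage of the C1–C2 bond in the carbene adduct (deformylation);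
- expulsion of the carbamate from the enaminol;
- poor facial selectivity at the ketone.

The fallback forms the same C2–C3 bond reductively and then restores the ketone. It sets out from 11. SmI2 (2.5 equiv), t-BuOH, THF, −78 °C should trigger a ketyl–carbonyl pinacol cyclisation. Samarium bridges both oxygens and can also bind the carbamate carbonyl, which should place the diol on the nitrogen face. The product would be the cis-diol benzyl (1S,2S,3S)-1-{[(benzyloxy)carbonyl]amino}-2,3-dihydroxy-3-phenylcyclopentane-1-carboxylate F1. Its unwanted C2 configuration is erased by oxidising the secondary carbinol with IBX (DMSO, rt), a reagent that converts 1,2-diols into ketols without glycol cleavage. The route is rejoined at 12.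

**Step 5.** The risks are over-reduction of the intermediate peroxide to the benzylic alcohol and incomplete conversion of a 1,2-disubstituted styrene. The fallback accepts the alcohol level and oxidises both carbinols together. It sets out from 9. Mukaiyama hydration (Mn(dpm)3 10 mol %, PhSiH3, O2, iPrOH, 0 °C → rt) should give benzyl (2S)-2-{[(benzyloxy)carbonyl]amino}-5-hydroxy-2-(hydroxymethyl)-5-phenylpentanoate F2 as an inconsequential pair of C5 epimers. A double Swern oxidation follows ((COCl)2, DMSO, CH2Cl2, −78 °C, then Et3N). Both hydroxyls are activated before base is added, so lactol formation is avoided. The route is rejoined at 11, bypassing 10.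

**Step 8.** The risk is failure of the hindered tertiary hydroxyl to exchange onto boron, so that the ketone between two fully substituted carbons stays unreduced. The fallback gives up delivery from oxygen and relies on steric approach control. It sets out from 12. A Luche reduction (NaBH4, CeCl3·7H2O, MeOH–THF, −40 °C) brings a small external hydride to the face opposite phenyl and CO2Bn. This should lead to the same trans-diol, so the route is rejoined at 13 (no new compound, F0).

**Further compounds**
F1 | step 7 | benzyl (1S,2S,3S)-1-{[(benzyloxy)carbonyl]amino}-2,3-dihydroxy-3-phenylcyclopentane-1-carboxylate (cis-diol) | O[C@H]1[C@](NC(=O)OCc2ccccc2)(C(=O)OCc2ccccc2)CC[C@]1(O)c1ccccc1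
F2 | step 5 | benzyl (2S)-2-{[(benzyloxy)carbonyl]amino}-5-hydroxy-2-(hydroxymethyl)-5-phenylpentanoate (C5 epimers) | OC[C@](NC(=O)OCc1ccccc1)(C(=O)OCc1ccccc1)CCC(O)c1ccccc1
F0 | step 8 | none | none
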